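The rate constants are those of an exercise; the flask was simulated.

Start from late times: there the target in a flask stands no higher than its equilibrium with the starting material allows.

    solid substrate ⇌ starting material, rate k1*(cs1 - [starting material]) while solid is left; crystals form when [starting material] > cs1 (cs1 = 7.3 mM, k1 = 2.63 s⁻¹)
    starting material ⇌ isomer of the product (K2 = 2.17, k2 = 0.00957 s⁻¹, Ea2 = 97.0 kJ mol⁻¹, ΔH2 = −28.0 kJ mol⁻¹)
    starting material ⇌ target (K3 = 3.2, k3 = 0.643 s⁻¹, Ea3 = 94.0 kJ mol⁻¹, ΔH3 = −41.0 kJ mol⁻¹)
    (constants at 60 °C)

| setting | ochre | teal | amber | grey |
|---|---|---|---|---|
| solid substrate | 10 mM | 10 mM | 10 mM | 10 mM |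
| temperature | 45 °C | 75 °C | 60 °C | 90 °C |
| time | 25 s | 25 s | 25 s | 25 s |

- solid substrate is a solid; its amount is given per volume of the solution
- constants are those at 60 °C; use the activation energies and enthalpies for any other temperature
- at the start none of the solid substrate is in solution
- what has only dissolved of solid substrate counts as not reacted

1. the flask with the highest amount of target, in percent of the solid substrate charged ("all alike" if they lie within 1.5 percentage points) (ochre / teal / amber / grey / all alike)
2. final target, as a percentage of the solid substrate charged, in ochre
3. final target, as a percentage of the solid substrate charged, in teal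
4. final target, as a percentage of the solid substrate charged, in amber
5. final target, as a percentage of the solid substrate charged, in grey

Take the starting material and target as a pair, a pre-equilibrium, with forward constant k and equilibrium constant K at the flask's temperature. With the pair's sum held at the charge, the net rate k·c(starting material) − (k/K)·c(target) integrates in closed form:

c(target)/charge = [K/(1+K)]·[1 − exp(−ln(2)·t/h)]

h = ln(2)/[k(1+1/K)]

In ochre, k is 0.130 s⁻¹ and K is 6.43, so the ceiling is 86.5% and the relaxation half-life of the step to target, both ways together, is 4.62 s. I start the clock at zero because dissolving, at 0.264 s, is far quicker than that. I set the isomer aside in ochre because its relaxation half-life of 4.89 min is far longer.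

Now turn the question round: what would make ochre lose? In amber the pair relaxes in 0.821 s, far less than the time allowed, so I expect the ratio of target to starting material to reach K there, and I take amber's ceiling as an upper bound, with the isomer set aside:

amber: below 76.2%

Ochre clears that bound if more than 3.06 half-lives fit into the time, and 5.41 fit:

ochre: 84.5%

K falls to 1.69 in teal and 0.942 in grey, which gives ceilings:

teal: below 62.8%

grey: below 48.5%

My pick is ochre.

The forecast also names ochre, with 83% in ochre, 47.7% in teal, 71.7% in amber and 32.7% in grey, holding that “target is set by its exothermic equilibrium”. For amber, teal and grey I give bounds where it gives numbers.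

The simulation gives ochre, with 83.0% in ochre, 48.1% in teal, 71.9% in amber and 32.7% in grey.

In ochre, the forward rate to target stood 71 times that to the isomer at 0.431 s, and the pair's 4.62 s lies far below the isomer step's 4.89 min; ochre ends with 1.59% isomer. Now repeat ochre at 30 °C: K is 13.8, h lengthens to 28.9 s, and the formula gives 42.1%. The computed flask holds 38.1% target, with 61.3% still starting material.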